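(The constants are those of an exercise.)

**Counting partner.** Count the coupling partner. Solid substrate dissolves, dissolved substrate couples with coupling partner to give target, target relaxes towards isomer of the product, and protic impurity quenches coupling partner on the side.

solid substrate 11 mM; coupling partner 0.800 equiv; protic impurity 2.20 mM; time 4.0 min

- how much target there is at 4.0 min, in percent of the solid substrate charged
- the change that raises the amount of target at 4.0 min, in percent of the solid substrate charged most ("none" if none brings more than 2 percentage points) (delta / eta / theta / none)
- amount of target at 4.0 min, in percent of the solid substrate charged, after delta

- delta: doubling the amount of coupling partner, all else as stated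
- eta: doubling the solubility in step 1, all else as stated
- theta: doubling the dissolution coefficient of step 1, all else as stated

    solid substrate ⇌ dissolved substrate, rate k1*(cs1 - [dissolved substrate]) while solid is left; crystals form when [dissolved substrate] > cs1 (cs1 = 4.7 mM, k1 = 0.021 s⁻¹)
    dissolved substrate + coupling partner → target (k2 = 63 L mol⁻¹ s⁻¹)
    target ⇌ isomer of the product (K3 = 2.2, k3 = 0.0053 s⁻¹)
    coupling partner + protic impurity → quenched reagent (k4 = 2.5 L mol⁻¹ s⁻¹)

**Feed first.** The flask holds 8.80 mM of coupling partner, less than the 11 mM of solid substrate, so it is the limiting reagent. At the charged c(coupling partner), dissolved substrate couples with a time constant of 1.80 s, far shorter than the 47.6 s of dissolving, so while coupling partner lasts we keep c(dissolved substrate) near zero and take the ceiling feed 5.92 mM min⁻¹. Coupling then spends the coupling partner in about 1.49 min, roughly linearly.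

**First number.** We treat the quench as a correction and compute only that toll: with c(protic impurity) held at its charge it is 2.16 mM. Target is born on average 3.26 min before the reading, and it relaxes with time constant 2.16 min towards an equilibrium share of 31.2%, so 46.5% of it survives. That gives 28.1%.

**Reforged link.** The toll is the weak link, since it claims nearly all of the protic impurity while holding it constant. Letting c(protic impurity) decay against the mean coupling partner gives 1.37 mM. The coupled budget is 7.43 mM, the charge of coupling partner less the toll, and the yield is 31.4%.

**The changes.** After delta the budget is at least 15.4 mM, above the 11 mM of substrate, so the substrate limits. Its feed lasts 1.86 min, which gives 47.9%. Eta doubles the solubility and theta the dissolution coefficient, so each doubles the ceiling feed, and the same reckoning gives 31.9%. Our choice is delta.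

**The result.** The forecast, on the ground that “Dissolution is the bottleneck”, gave 32% (29% to 35%), delta, and 48.7% (45% to 52%). The simulation gives 31.9%, and delta at 48.9%, a gain of 17 percentage points against 0 points for eta and −0.022 points for theta.

**Budget held.** In the flask, the half-life of coupling partner by quenching at charged concentrations is 2.1 min, longer than the 0.987 min at which dissolving reaches the midpoint of its turnover. Target and isomer of the product together stand at 67.8% of the solid substrate charged, against a budget of 67.5%, and the same flask read at 2.5 min holds 42.6% target and 25.2% isomer of the product, again 67.8%.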